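Slowness was where I began: I turned each constant into a time at the charged amounts, to see which steps were slow against the run.

| setting | birch | cedar | oak | ash |
|---|---|---|---|---|
| starting material | 0.10 M | 0.10 M | 0.10 M | 0.10 M |
| protic impurity | 0.0200 M | 0.0200 M | 0.0200 M | 0.0200 M |
| temperature | 40 °C | 55 °C | 25 °C | 70 °C |
| time | 30 s | 30 s | 30 s | 30 s |

    starting material → target, rate k1*[starting material]/(1 + ([starting material]/sat1)) (sat1 = 0.0532 M, k1 = 0.0547 s⁻¹, Ea1 = 80.0 kJ mol⁻¹)
    target → over-reaction product (k2 = 0.0390 s⁻¹, Ea2 = 71.0 kJ mol⁻¹)
    starting material + protic impurity → quenched substrate (k3 = 4.95 M⁻¹ s⁻¹, Ea3 = 42.0 kJ mol⁻¹)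
    crystals ⇌ target, rate k4*(cs4 - [target]) while solid is left; crystals form when [target] > cs4 (cs4 = 33 mM, k4 = 0.717 s⁻¹)
    (constants at 40 °C)

- for target the crystals are counted in
- as a solid, counted per litre of solution: crystals
- the constants hold at 40 °C; other temperatures follow from the activation energies

- the best flask by amount of target, in percent of the starting material charged; "all alike" if 1.5 percentage points covers them all (birch / cedar / oak / ash / all alike)
- amount of target at the end, in percent of the starting material charged, birch
- amount of target at the end, in percent of the starting material charged, cedar
- amount of target at the end, in percent of the starting material charged, oak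
- amount of target at the end, in percent of the starting material charged, ash

I reckoned birch by hand, at the temperature where the constants are given.

1. Unslowed, step 1 has the feed time U = 1/k1 = 18.3 s.
2. The impurity's time against the charge, 1/(k3·cA), was 2.02 s, much shorter than U. So I took its charge off at once, which left C = 80.0 mM of starting material to feed step 1.
3. At that C the saturation term stretches the feed. F = U(1 + C/sat1) = 45.8 s is the stretched feed time, the time constant the feed has when it starts.
4. Target's life, L = 1/k2, was 25.6 s, which lies between the two feed times. So I could drop neither making nor losing.
5. With a pseudo-first-order feed of time T, target at time t is C·L/(T−L)·(e^(−t/T) − e^(−t/L)).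
6. Slow extreme: T = F for the whole of 30 s gave 21.3 % of the charge in birch.
7. Fast extreme: T = U gave 32.5 % in birch. I left crystals out of both extremes as a simplification, untested by this reckoning.
8. The real feed time starts near F, which is longer than U. As starting material is used, that time moves towards U. So I committed birch to lie between those two figures, and I reckoned no other flask by hand.

The forecast named birch, with birch 25.3 % (24.3 % to 26.3 %), cedar 5.7 %, oak 9.5 % and ash 0.001 %, on the ground that “the impurity removes about 0.02 M of starting material within seconds”.

The run gave birch 25.2 %, cedar 5.73 %, oak 9.51 % and ash 0 %, so birch was best, and birch stood between the figures from F = 45.8 s and U. Birch held 0 % crystals at 30.0 s. The birch answer moved by 5 points at a stop of 17.4 s or 62.8 s. For the neighbour, ash's charges kept at 55 °C, I got U = 4.49 s, F = 11.2 s and L = 7.37 s. The run outlasted L there, and the extremes changed places: F gave 7.96 %, U gave 3.24 %. That flask gave 5.73 %.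

The numbers stand for no real mixture; the result is computed.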